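Atom labels: the chroman carrying two aryl groups is benzo ring A plus pyran ring C (O1, C2, C3, C4, C4a, C8a), with ring B on C3. The central benzene is ring D (D1 bonded to C4, OMe on D2, OH on D4, D6 bonded to C3'). The isoflavan-type chroman is pyran ring E (O1' to C8a') plus benzo ring F.
Cuts: the four phenols are masked as benzyl ethers and C4 is taken back to its cis epimer. Both chromans are then traced to 2H-chromenes, and C3=C4 and C3'=C4' are cut together to a ketone/ketone pair and a ketone/aldehyde pair.
Enabling feature: the C8a–O1–C2H2 link in ring C and the C8a'–O1'–C2'H2 link in ring E each hold two benzylic carbons (C3 with C4, C3' with C4') in a 1,6 relation. Each pair can therefore exist as two carbonyl carbons of the same polarity, which titanium joins into a six-membered ring.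
The open tetracarbonyl compound is cut further at O1–C2 (ring A phenol + ring B chloroketone), at O1'–C2' (ring F phenol + ring D bromoketone) and at C4–D1 (ring D aryllithium + ring A aldehyde).
Forward order: D–F ether, acetals, C4–D1 bond, oxidation, unmasking, A–B ether. Rings C and E then arise together, and no heterocycle exists before that point.
Stereochemistry: one chiral Ir catalyst adds H2 to both alkenes (C3' R; C3 R and C4 R, cis by syn addition). Base equilibration then inverts only the doubly benzylic C4 to S (trans).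

Key step: step 16

Assumption: the route is written for the enantiomer of tBu-PHOX that delivers hydrogen to the face giving 3'R and 3R; a test on 3-phenyl-2H-chromene fixes which one this is.

Step 1
Reactants: 1 2,6-dimethoxyphenol
Product: 2 benzyl ether 2-(benzyloxy)-1,3-dimethoxybenzene
Conditions: BnBr, K2CO3, DMF, 60 °C
Reagents that add atoms: benzyl bromide, BrCc1ccccc1
Why: Williamson ether synthesis at the only acidic site; benzyl is chosen so that all four phenol masks can fall together in the last step.

Step 2
Reactants: 2 2-(benzyloxy)-1,3-dimethoxybenzene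
Product: 3 aryl bromide 2-(benzyloxy)-4-bromo-1,3-dimethoxybenzene
Conditions: NBS (1.0 equiv), MeCN, 0 °C to rt
Reagents that add atoms: N-bromosuccinimide, O=C1CCC(=O)N1Br
Why: Electrophilic aromatic bromination; in 1,2,3-trialkoxybenzenes the central alkoxy group is twisted out of conjugation, so attack should go para to one outer OMe and ortho to the other, as it does with 1,2,3-trimethoxybenzene.

Step 3
Reactants: 3 2-(benzyloxy)-4-bromo-1,3-dimethoxybenzene; 4 2-chloro-N-methoxy-N-methylacetamide
Product: 7 ring B chloroketone 1-[3-(benzyloxy)-2,4-dimethoxyphenyl]-2-chloroethan-1-one, via aryllithium 5 (not isolated), via lithium hemiaminal adduct 6 (not isolated)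
Conditions: nBuLi, THF, −78 °C; then 4, −78 to −20 °C; 1 M HCl
Reagents that add atoms: none
Why: Bromine–lithium exchange followed by the Weinreb ketone synthesis; adduct 6 holds until the acid quench, so over-addition is not expected, and the electron-rich ring is spared a separate alpha-halogenation.

Step 4
Reactants: 8 2,4-dihydroxybenzaldehyde
Product: 9 monobenzyl ether 4-(benzyloxy)-2-hydroxybenzaldehyde
Conditions: BnBr (1.0 equiv), NaHCO3, MeCN, reflux
Reagents that add atoms: benzyl bromide, BrCc1ccccc1
Why: Regioselective Williamson ether synthesis; the 2-OH is hydrogen-bonded to the formyl group, so a weak base should engage only the 4-OH.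

Step 5
Reactants: 9 4-(benzyloxy)-2-hydroxybenzaldehyde
Product: 10 ring A aldehyde 4-(benzyloxy)-2-(methoxymethoxy)benzaldehyde
Conditions: MOMCl, K2CO3, acetone, reflux
Reagents that add atoms: chloromethyl methyl ether, COCCl
Why: Acetal-type O-alkylation of the chelated phenol; MOM withstands the organolithium and oxidation steps and leaves in the same acid treatment as the dioxolanes.

Step 6
Reactants: 11 3,5-dihydroxyacetophenone
Product: 12 monomethyl ether 1-(3-hydroxy-5-methoxyphenyl)ethan-1-one
Conditions: MeI (1.0 equiv), K2CO3, acetone, rt to reflux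
Reagents that add atoms: iodomethane, CI
Why: Williamson ether synthesis on a symmetrical diphenol, run as a statistical monoalkylation; the monoether is separated from recyclable diol and from the diether by their different acidity and polarity.

Step 7
Reactants: 12 1-(3-hydroxy-5-methoxyphenyl)ethan-1-one
Product: 13 bromophenol 1-(2-bromo-5-hydroxy-3-methoxyphenyl)ethan-1-one
Conditions: NBS (1.0 equiv), MeCN, −10 °C to rt
Reagents that add atoms: N-bromosuccinimide, O=C1CCC(=O)N1Br
Why: Electrophilic aromatic bromination; the free phenol is the strongest donor and directs para, to the carbon that is also ortho to OMe (the later D1), as 3-hydroxyacetophenone brominates at C6, and without acid the ring reacts faster than the methyl ketone.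

Step 8
Reactants: 13 1-(2-bromo-5-hydroxy-3-methoxyphenyl)ethan-1-one
Product: 14 benzyl ether 1-[5-(benzyloxy)-2-bromo-3-methoxyphenyl]ethan-1-one
Conditions: BnBr, K2CO3, DMF, rt
Reagents that add atoms: benzyl bromide, BrCc1ccccc1
Why: Williamson ether synthesis on the single phenol, which fixes the OMe (D2) and OBn (D4) pattern of ring D.

Step 9
Reactants: 14 1-[5-(benzyloxy)-2-bromo-3-methoxyphenyl]ethan-1-one
Product: 15 ring D bromoketone 1-[5-(benzyloxy)-2-bromo-3-methoxyphenyl]-2-bromoethan-1-one
Conditions: CuBr2 (2 equiv), EtOAc–CHCl3, reflux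
Reagents that add atoms: copper dibromide, [Cu+2].[Br-].[Br-]
Why: Heterogeneous alpha-bromination of an aryl methyl ketone through its enol; the method is established for 3,5-dialkoxyacetophenones, where it stops at the monobromide and spares the activated ring.

Step 10
Reactants: 15 1-[5-(benzyloxy)-2-bromo-3-methoxyphenyl]-2-bromoethan-1-one; 9 4-(benzyloxy)-2-hydroxybenzaldehyde
Product: 16 D–F keto aldehyde 4-(benzyloxy)-2-{2-[5-(benzyloxy)-2-bromo-3-methoxyphenyl]-2-oxoethoxy}benzaldehyde
Conditions: K2CO3, acetone, rt
Reagents that add atoms: none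
Why: Williamson ether synthesis of a salicylaldehyde with a phenacyl bromide (O1'–C2' bond); carbonate at room temperature is the usual way to stop at the ether before Rap–Stoermer condensation sets in.

Step 11
Reactants: 16 D–F keto aldehyde
Product: 17 bis(dioxolane) 2-[5-(benzyloxy)-2-bromo-3-methoxyphenyl]-2-{[5-(benzyloxy)-2-(1,3-dioxolan-2-yl)phenoxy]methyl}-1,3-dioxolane
Conditions: (TMSOCH2)2, TMSOTf (cat.), CH2Cl2, −78 °C to rt; pyridine
Reagents that add atoms: 1,2-bis(trimethylsilyloxy)ethane, C[Si](C)(C)OCCO[Si](C)(C)C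
Why: Noyori acetalisation, driven by Si–O–Si bond formation under aprotic conditions, should mask the aldehyde and the hindered alpha-aryloxy ketone in one operation without acid-catalysed aldol closure.

Step 12
Reactants: 17 bis(dioxolane) aryl bromide; 10 4-(benzyloxy)-2-(methoxymethoxy)benzaldehyde
Product: 19 diaryl carbinol (ring A and ring D on the later C4; racemic at this carbon), via aryllithium 18 (not isolated)
Conditions: nBuLi, THF, −78 °C; then 10, −78 to 0 °C; aq. NH4Cl
Reagents that add atoms: none
Why: Bromine–lithium exchange outruns deprotonation at −78 °C, the flanking OMe and dioxolane oxygens hold the aryllithium, and 1,2-addition to a formyl group is the reliable way to a tri-ortho-substituted diaryl carbon (C4–D1 bond); the carbinol centre forms without control and is erased in step 13.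

Step 13
Reactants: 19 diaryl carbinol
Product: 20 masked benzophenone (C4 ketone between ring A and ring D)
Conditions: IBX, DMSO, rt
Reagents that add atoms: none
Why: Hypervalent iodine oxidation of an activated benzhydrol under neutral conditions, which MOM, dioxolane and benzyl groups tolerate.

Step 14
Reactants: 20 masked benzophenone
Product: 21 phenol 4-(benzyloxy)-2-(2-{5-(benzyloxy)-2-[4-(benzyloxy)-2-hydroxybenzoyl]-3-methoxyphenyl}-2-oxoethoxy)benzaldehyde
Conditions: 3 M HCl, THF, 45 °C
Reagents that add atoms: water, O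
Why: Acid hydrolysis removes both dioxolanes and the MOM acetal in one operation; aryl benzyl and methyl ethers are inert to dilute acid, and the released carbonyl groups are deactivated by ortho and para alkoxy donors, which should hold back acid-catalysed aldol closure.

Step 15
Reactants: 21 phenol; 7 ring B chloroketone
Product: 22 tetracarbonyl precursor 4-(benzyloxy)-2-{2-[5-(benzyloxy)-2-(4-(benzyloxy)-2-{2-[3-(benzyloxy)-2,4-dimethoxyphenyl]-2-oxoethoxy}benzoyl)-3-methoxyphenyl]-2-oxoethoxy}benzaldehyde
Conditions: K2CO3, DMF, rt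
Reagents that add atoms: none
Why: Williamson ether synthesis of a 2-hydroxybenzophenone with an alpha-chloroketone (O1–C2 bond); the phenol is by far the most acidic site, and carbonate at room temperature keeps the alpha-aryloxy ketones from aldol closure onto the neighbouring carbonyl groups.

Step 16
Reactants: 22 tetracarbonyl precursor
Product: 24 bis(2H-chromene) 7-(benzyloxy)-4-{4-(benzyloxy)-2-[7-(benzyloxy)-2H-chromen-3-yl]-6-methoxyphenyl}-3-[3-(benzyloxy)-2,4-dimethoxyphenyl]-2H-chromene, via titanium bis(pinacolate) 23 (not isolated)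
Conditions: TiCl4, Zn, pyridine, THF, reflux; then 22 in THF by syringe pump over 12 h (high dilution), reflux; aq. K2CO3
Reagents that add atoms: none
Why: Zn reduces TiCl4 to low-valent titanium, which passes single electrons to the carbonyl groups; in each pair the partner that is reduced more easily (the C4 diaryl ketone, the C4' aryl aldehyde) becomes the ketyl and bonds to the tethered C3 or C3' ketone carbon, and the titanium pinacolate 23 then gives up both oxygens to the metal at reflux and leaves the alkene. The closest known reaction type is the intramolecular McMurry coupling of 2-(acylmethoxy)aryl ketones and aldehydes to 2H-chromenes, here run at two independent sites of one molecule. Ring C closes by 6-exo-trig attack of C4 on the C3 carbonyl group across C4a, C8a, O1 and C2, and ring E closes in the same 6-exo-trig mode by attack of C4' on the C3' carbonyl group across C4a', C8a', O1' and C2'. No stereocentre is formed; the crowded C4–D1 axis should make 24 a racemic pair of slowly interconverting atropisomers, which matters only in step 17. Pairing selectivity is needed and comes from the two O–CH2 tethers, since C4 with C3' would give a benzocyclobutene and every other crossed pair a ring of nine or more members, while high dilution holds back coupling between molecules. Chemoselectivity against loss of the aryloxy groups alpha to C3 and C3' is also needed and rests on the first ketyls sitting on carbons without an alpha leaving group, on the pyridine buffer, on slow addition, and on the Zn-based reagent, which leaves aryl benzyl ethers alone.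

Step 17
Reactants: 24 bis(2H-chromene)
Product: 26 cis tetrabenzyl ether (3R,4R)-7-(benzyloxy)-4-{4-(benzyloxy)-2-[(3R)-7-(benzyloxy)chroman-3-yl]-6-methoxyphenyl}-3-[3-(benzyloxy)-2,4-dimethoxyphenyl]chroman, via half-reduced chromene 25 (not isolated)
Conditions: [Ir(cod)(tBu-PHOX)]BArF (5 mol %, enantiomer giving the (3R,4R,3'R) product), H2 (5 bar, then 100 bar), CH2Cl2, rt, then 40 °C
Reagents that add atoms: none
Why: Proposed new method: cationic Ir–P,N dihydride complexes reduce unfunctionalised alkenes by coordination, migratory insertion and reductive elimination, with syn delivery of both hydrogens to the face left open by the oxazoline tert-butyl group; the closest known reaction types are the Ir–phosphinooxazoline hydrogenation of 3-aryl-2H-chromenes to isoflavans, which covers C3'=C4' and should give 25 (3'R) at low pressure, and that of tetrasubstituted aryl-substituted cyclic alkenes such as indenes and dihydronaphthalenes, which has not been shown on a 3,4-diaryl-2H-chromene; C3 and C3' share the same local environment (aryl, CH2O, ring alkene carbon), so one ligand enantiomer should give R at both, syn addition then fixes C4 as R (cis), and because ring D stands perpendicular to the alkene the metal can enter only over its OMe edge, so the atropisomer that offers this edge on the catalyst's face reacts and rotation about C4–D1 at 40 °C should feed the other one into it.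

Step 18
Reactants: 26 cis tetrabenzyl ether
Product: 28 trans tetrabenzyl ether (3R,4S)-7-(benzyloxy)-4-{4-(benzyloxy)-2-[(3R)-7-(benzyloxy)chroman-3-yl]-6-methoxyphenyl}-3-[3-(benzyloxy)-2,4-dimethoxyphenyl]chroman, via C4 potassium carbanion 27 (not isolated)
Conditions: KOtBu (0.3 equiv), DMSO, argon, rt to 50 °C; aq. NH4Cl
Reagents that add atoms: none
Why: Base-mediated epimerisation as known for cis-3,4-diarylchromans; only C4–H is doubly benzylic, so reversible deprotonation touches C4 alone and the mixture should settle on the more stable trans isomer (4S), while the singly benzylic C3–H and C3'–H keep their configuration.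

Step 19
Reactants: 28 trans tetrabenzyl ether
Product: 29 target (3R,4S)-4-{4-hydroxy-2-[(3R)-7-hydroxychroman-3-yl]-6-methoxyphenyl}-3-(3-hydroxy-2,4-dimethoxyphenyl)chroman-7-ol
Conditions: H2 (1 atm), Pd/C, EtOAc–MeOH, rt
Reagents that add atoms: none
Why: Hydrogenolysis of four aryl benzyl ethers; the chroman O–CH2 bonds are not benzylic, the methyl ethers and the C4–aryl bonds are inert, and no stereocentre is touched.

Compound list
1 | 2,6-dimethoxyphenol | COc1cccc(OC)c1O | starting material
2 | 2-(benzyloxy)-1,3-dimethoxybenzene | COc1cccc(OC)c1OCc1ccccc1 | intermediate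
3 | 2-(benzyloxy)-4-bromo-1,3-dimethoxybenzene | COc1ccc(Br)c(OC)c1OCc1ccccc1 | intermediate
4 | 2-chloro-N-methoxy-N-methylacetamide | CON(C)C(=O)CCl | starting material
5 | [3-(benzyloxy)-2,4-dimethoxyphenyl]lithium (not isolated) | COc1ccc([Li])c(OC)c1OCc1ccccc1 | intermediate
6 | lithium 1-[3-(benzyloxy)-2,4-dimethoxyphenyl]-2-chloro-1-[methoxy(methyl)amino]ethan-1-olate (not isolated) | COc1ccc(C([O-])(CCl)N(C)OC)c(OC)c1OCc1ccccc1.[Li+] | intermediate
7 | 1-[3-(benzyloxy)-2,4-dimethoxyphenyl]-2-chloroethan-1-one | COc1ccc(C(=O)CCl)c(OC)c1OCc1ccccc1 | intermediate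
8 | 2,4-dihydroxybenzaldehyde | O=Cc1ccc(O)cc1O | starting material
9 | 4-(benzyloxy)-2-hydroxybenzaldehyde | O=Cc1ccc(OCc2ccccc2)cc1O | intermediate
10 | 4-(benzyloxy)-2-(methoxymethoxy)benzaldehyde | COCOc1cc(OCc2ccccc2)ccc1C=O | intermediate
11 | 3,5-dihydroxyacetophenone | CC(=O)c1cc(O)cc(O)c1 | starting material
12 | 1-(3-hydroxy-5-methoxyphenyl)ethan-1-one | CC(=O)c1cc(O)cc(OC)c1 | intermediate
13 | 1-(2-bromo-5-hydroxy-3-methoxyphenyl)ethan-1-one | CC(=O)c1cc(O)cc(OC)c1Br | intermediate
14 | 1-[5-(benzyloxy)-2-bromo-3-methoxyphenyl]ethan-1-one | CC(=O)c1cc(OCc2ccccc2)cc(OC)c1Br | intermediate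
15 | 1-[5-(benzyloxy)-2-bromo-3-methoxyphenyl]-2-bromoethan-1-one | O=C(CBr)c1cc(OCc2ccccc2)cc(OC)c1Br | intermediate
16 | 4-(benzyloxy)-2-{2-[5-(benzyloxy)-2-bromo-3-methoxyphenyl]-2-oxoethoxy}benzaldehyde | O=Cc1ccc(OCc2ccccc2)cc1OCC(=O)c1cc(OCc2ccccc2)cc(OC)c1Br | intermediate
17 | 2-[5-(benzyloxy)-2-bromo-3-methoxyphenyl]-2-{[5-(benzyloxy)-2-(1,3-dioxolan-2-yl)phenoxy]methyl}-1,3-dioxolane | COc1cc(OCc2ccccc2)cc(C2(COc3cc(OCc4ccccc4)ccc3C3OCCO3)OCCO2)c1Br | intermediate
18 | aryllithium from 17, Li in place of Br at D1 (not isolated) | COc1cc(OCc2ccccc2)cc(C2(COc3cc(OCc4ccccc4)ccc3C3OCCO3)OCCO2)c1[Li] | intermediate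
19 | diaryl carbinol: CH(OH) between D1 of the bis(dioxolane) unit and the 4-(benzyloxy)-2-(methoxymethoxy)phenyl ring, racemic | COc1cc(OCc2ccccc2)cc(C2(COc3cc(OCc4ccccc4)ccc3C3OCCO3)OCCO2)c1C(O)c1ccc(OCc2ccccc2)cc1OCOC | intermediate
20 | masked benzophenone: ketone derived from 19 | COc1cc(OCc2ccccc2)cc(C2(COc3cc(OCc4ccccc4)ccc3C3OCCO3)OCCO2)c1C(=O)c1ccc(OCc2ccccc2)cc1OCOC | intermediate
21 | 4-(benzyloxy)-2-(2-{5-(benzyloxy)-2-[4-(benzyloxy)-2-hydroxybenzoyl]-3-methoxyphenyl}-2-oxoethoxy)benzaldehyde | COc1cc(OCc2ccccc2)cc(C(=O)COc2cc(OCc3ccccc3)ccc2C=O)c1C(=O)c1ccc(OCc2ccccc2)cc1O | intermediate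
22 | tetracarbonyl precursor (C3 ketone, C4 ketone, C3' ketone, C4' aldehyde; four benzyl ethers) | COc1ccc(C(=O)COc2cc(OCc3ccccc3)ccc2C(=O)c2c(OC)cc(OCc3ccccc3)cc2C(=O)COc2cc(OCc3ccccc3)ccc2C=O)c(OC)c1OCc1ccccc1 | intermediate
23 | titanium-bound bis(pinacolate), drawn as the parent tetraol; carbinol centres undefined and lost on deoxygenation (not isolated) | COc1ccc(C2(O)COc3cc(OCc4ccccc4)ccc3C2(O)c2c(OC)cc(OCc3ccccc3)cc2C2(O)COc3cc(OCc4ccccc4)ccc3C2O)c(OC)c1OCc1ccccc1 | intermediate
24 | bis(2H-chromene), no stereocentre, racemic about the C4–D1 axis | COc1ccc(C2=C(c3c(OC)cc(OCc4ccccc4)cc3C3=Cc4ccc(OCc5ccccc5)cc4OC3)c3ccc(OCc4ccccc4)cc3OC2)c(OC)c1OCc1ccccc1 | intermediate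
25 | half-reduced compound: upper 3,4-diaryl-2H-chromene, lower (3'R)-chroman (not isolated) | COc1ccc(C2=C(c3c(OC)cc(OCc4ccccc4)cc3[C@@H]3COc4cc(OCc5ccccc5)ccc4C3)c3ccc(OCc4ccccc4)cc3OC2)c(OC)c1OCc1ccccc1 | intermediate
26 | cis tetrabenzyl ether (3R,4R,3'R) | COc1ccc([C@@H]2COc3cc(OCc4ccccc4)ccc3[C@@H]2c2c(OC)cc(OCc3ccccc3)cc2[C@@H]2COc3cc(OCc4ccccc4)ccc3C2)c(OC)c1OCc1ccccc1 | intermediate
27 | C4 potassium carbanion of 26 (3R,3'R) (not isolated) | COc1ccc([C@@H]2COc3cc(OCc4ccccc4)ccc3[C-]2c2c(OC)cc(OCc3ccccc3)cc2[C@@H]2COc3cc(OCc4ccccc4)ccc3C2)c(OC)c1OCc1ccccc1.[K+] | intermediate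
28 | trans tetrabenzyl ether (3R,4S,3'R) | COc1ccc([C@@H]2COc3cc(OCc4ccccc4)ccc3[C@H]2c2c(OC)cc(OCc3ccccc3)cc2[C@@H]2COc3cc(OCc4ccccc4)ccc3C2)c(OC)c1OCc1ccccc1 | intermediate
29 | CNP0305801.1, (3R,4S,3'R) | COc1ccc([C@@H]2COc3cc(O)ccc3[C@H]2c2c(OC)cc(O)cc2[C@@H]2COc3cc(O)ccc3C2)c(OC)c1O | target

Total step count: 19.
Longest linear sequence: 14 steps (steps 6 to 19, from 11 to 29). The ring B branch (steps 1 to 3) joins at step 15. The ring A/F branch (steps 4 and 5) joins at steps 10 and 12.

Steps most likely to fail

**Step 17.** Hydrogen uptake at the tetrasubstituted alkene, which is flanked by two twisted aryl groups, may be too slow. Facial selectivity may also be poor if rotation about C4–D1 does not feed the matched atropisomer.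
- The fallback sets out from 24 and comes back at 26.
- The Ir hydrogenation is run at 5 bar only, which is the known isoflav-3-ene case, and 25 is isolated.
- The hindered alkene is then reduced without a bulky complex by Kursanov–Parnes ionic hydrogenation (Et3SiH, CF3CO2H, CH2Cl2, 0 °C). The proton goes to C3, rings A and D stabilise the C4 cation, and the silane delivers hydride anti to ring B, which again gives a cis pair.
- The sense at C3 is not controlled in this variant. Because C3' is already R, 26 and the (3S,4S,3'R) cis isomer F1 are diastereomers and are parted by chromatography.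

**Step 16.** Three processes threaten the double closure: reductive cleavage of the aryloxy groups alpha to the C3 and C3' ketones, reduction followed by cyclisation across the two ortho acyl groups of ring D, and stalling at the hindered pinacolate stage.
- The fallback sets out from 16 and comes back at 24. It closes one ring at a time, so that no ortho-diacyl arene ever meets titanium, and it needs no acetals.
- A single McMurry coupling of 16 (TiCl4, Zn, pyridine, THF, reflux) closes ring E to 7-(benzyloxy)-3-[5-(benzyloxy)-2-bromo-3-methoxyphenyl]-2H-chromene F2.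
- nBuLi at −78 °C gives the chromenyl-substituted aryllithium F3, which adds to 10 to give the diaryl carbinol F4.
- IBX oxidises this to the MOM-protected benzophenone F5, and dilute HCl in THF frees the 2-hydroxybenzophenone F6.
- K2CO3 and 7 in DMF give the C3/C4 diketone F7, in which only one carbonyl pair is left.
- A second McMurry coupling closes ring C.

**Step 18.** Deprotonation of the electron-rich C4–H, whose ring D cannot become coplanar, may be too slow. Ring opening by beta-elimination of the aryloxide from C3–H may compete.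
- The fallback sets out from 25 (isolated as described for step 17) and comes back at 28. It moves the equilibration from C4 to C3 by raising C2 to the lactone level.
- Allylic oxidation of C2 with [C5H5NH][CrO3Cl] in CH2Cl2 gives the 3,4-diarylcoumarin F8.
- Conjugate reduction with SmI2 and t-BuOH in THF is followed by equilibration of the lactone alpha-carbon with DBU. This gives the trans-3,4-dihydrocoumarins, the (3R,4S,3'R) lactone F9 and the (3S,4R,3'R) lactone F10, which are separated as diastereomers.
- LiAlH4 reduces F9 to the ring-opened phenol alcohol F11.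
- A Mitsunobu reaction (DIAD, PPh3, THF) re-forms O1–C2 at the primary carbon without touching C3 or C4.

Further compounds
F1 | step 17 | cis tetrabenzyl ether (3S,4S,3'R), diastereomer of 26 | COc1ccc([C@H]2COc3cc(OCc4ccccc4)ccc3[C@H]2c2c(OC)cc(OCc3ccccc3)cc2[C@@H]2COc3cc(OCc4ccccc4)ccc3C2)c(OC)c1OCc1ccccc1
F2 | step 16 | 7-(benzyloxy)-3-[5-(benzyloxy)-2-bromo-3-methoxyphenyl]-2H-chromene | COc1cc(OCc2ccccc2)cc(C2=Cc3ccc(OCc4ccccc4)cc3OC2)c1Br
F3 | step 16 | aryllithium from F2, Li in place of Br | COc1cc(OCc2ccccc2)cc(C2=Cc3ccc(OCc4ccccc4)cc3OC2)c1[Li]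
F4 | step 16 | diaryl carbinol from F3 and 10, racemic | COc1cc(OCc2ccccc2)cc(C2=Cc3ccc(OCc4ccccc4)cc3OC2)c1C(O)c1ccc(OCc2ccccc2)cc1OCOC
F5 | step 16 | MOM-protected benzophenone carrying the lower 2H-chromene | COc1cc(OCc2ccccc2)cc(C2=Cc3ccc(OCc4ccccc4)cc3OC2)c1C(=O)c1ccc(OCc2ccccc2)cc1OCOC
F6 | step 16 | 2-hydroxybenzophenone carrying the lower 2H-chromene | COc1cc(OCc2ccccc2)cc(C2=Cc3ccc(OCc4ccccc4)cc3OC2)c1C(=O)c1ccc(OCc2ccccc2)cc1O
F7 | step 16 | C3/C4 diketone carrying the lower 2H-chromene | COc1ccc(C(=O)COc2cc(OCc3ccccc3)ccc2C(=O)c2c(OC)cc(OCc3ccccc3)cc2C2=Cc3ccc(OCc4ccccc4)cc3OC2)c(OC)c1OCc1ccccc1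
F8 | step 18 | 3,4-diarylcoumarin (C2 carbonyl) with (3'R)-chroman | COc1ccc(C2=C(c3c(OC)cc(OCc4ccccc4)cc3[C@@H]3COc4cc(OCc5ccccc5)ccc4C3)c3ccc(OCc4ccccc4)cc3OC2=O)c(OC)c1OCc1ccccc1
F9 | step 18 | trans-3,4-dihydrocoumarin (3R,4S,3'R) | COc1ccc([C@@H]2C(=O)Oc3cc(OCc4ccccc4)ccc3[C@H]2c2c(OC)cc(OCc3ccccc3)cc2[C@@H]2COc3cc(OCc4ccccc4)ccc3C2)c(OC)c1OCc1ccccc1
F10 | step 18 | trans-3,4-dihydrocoumarin (3S,4R,3'R) | COc1ccc([C@H]2C(=O)Oc3cc(OCc4ccccc4)ccc3[C@@H]2c2c(OC)cc(OCc3ccccc3)cc2[C@@H]2COc3cc(OCc4ccccc4)ccc3C2)c(OC)c1OCc1ccccc1
F11 | step 18 | ring-opened phenol alcohol (C2 as CH2OH, C8a as phenol; C3 R, C4 S, C3' R in the numbering of the target) | COc1ccc([C@H](CO)[C@@H](c2ccc(OCc3ccccc3)cc2O)c2c(OC)cc(OCc3ccccc3)cc2[C@@H]2COc3cc(OCc4ccccc4)ccc3C2)c(OC)c1OCc1ccccc1
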